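## Retrosynthetic overview

1. The target, a (2E,4R)-4-acetoxygeranyl ether of 4-hydroxy-5-methylcoumarin, comes from O-acetylation of the (4R)-allylic alcohol in the last step.
2. The (4R)-alcohol comes from forming the side-chain C4–C5 bond, and the only stereocentre, by chiral-phosphoric-acid-catalysed prenylboration of an (E)-α-methyl-γ-(coumarinyloxy) enal with a tertiary 1,1-dimethylallyl pinacolboronate (allylic transposition gives the linear prenyl group).
3. The enal comes from E-selective allylic oxidation of the 4-O-prenyl ether, which comes from O-alkylation of 4-hydroxy-5-methylcoumarin with prenol.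
4. Rings: the benzene ring is bought; only the pyranone ring is built, in the first step, from 2'-hydroxy-6'-methylacetophenone and diethyl carbonate.

Assumption: the Grignard solution of step 4 and the phosphoric acid catalyst of step 5 are catalogue items. The sense of induction of the (R)-catalyst is taken from its allylborations of aryl and alkenyl aldehydes (Re-face attack); if the measured sense were opposite, the (S)-catalyst would be used.

## Route

Step 1
Reactants: 1 1-(2-hydroxy-6-methylphenyl)ethan-1-one; 2 diethyl carbonate
Product: 4 4-hydroxy-5-methyl-2H-chromen-2-one, via β-keto ester 3 (not isolated)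
Conditions: NaH (4 equiv), toluene, 110 °C; then 2 M HCl
Reagents that add atoms: none
Why: Claisen-type C-ethoxycarbonylation of the methyl ketone enolate gives β-keto ester 3, whose phenoxide lactonises onto the ester to close the pyranone ring (standard 4-hydroxycoumarin synthesis); the ring methyl ortho to the acetyl group becomes C5-methyl.

Step 2
Reactants: 4 4-hydroxy-5-methyl-2H-chromen-2-one; 5 3-methylbut-2-en-1-ol
Product: 6 5-methyl-4-[(3-methylbut-2-en-1-yl)oxy]-2H-chromen-2-one
Conditions: PPh3 (1.3 equiv), DIAD (1.3 equiv), THF, 0 °C to rt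
Reagents that add atoms: none
Why: Mitsunobu etherification: the acidic enolic 4-OH (pKa about 4) is alkylated at oxygen by the activated primary allylic alcohol under neutral conditions, which favours O4- over C3-alkylation.

Step 3
Reactants: 6 5-methyl-4-[(3-methylbut-2-en-1-yl)oxy]-2H-chromen-2-one
Product: 7 (2E)-2-methyl-4-[(5-methyl-2-oxo-2H-chromen-4-yl)oxy]but-2-enal
Conditions: SeO2 (1.2 equiv), 1,4-dioxane, 80 °C, 3 h
Reagents that add atoms: selenium dioxide, O=[Se]=O
Why: Riley allylic oxidation (ene reaction, then [2,3]-sigmatropic shift) attacks the (E)-methyl of the trisubstituted alkene, as it does in prenyl acetate, and gives the (E)-enal; the electron-poor coumarin C3=C4 bond and the aryl methyl are left alone.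

Step 4
Reactants: 8 (3-methylbut-2-en-1-yl)magnesium chloride; 9 2-isopropoxy-4,4,5,5-tetramethyl-1,3,2-dioxaborolane
Product: 11 4,4,5,5-tetramethyl-2-(2-methylbut-3-en-2-yl)-1,3,2-dioxaborolane, via ate complex 10 (not isolated)
Conditions: THF, −78 °C to 0 °C; then HCl (2 M in Et2O, 1 equiv)
Reagents that add atoms: none
Why: allylic Grignard reagents attack boron electrophiles through their γ-terminus (SE2′ borylation), so the tertiary 1,1-dimethylallyl boronate forms after acid collapse of ate complex 10; pinacol allylboronates do not undergo 1,3-boron shift at room temperature.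

Step 5
Reactants: 7 (2E)-2-methyl-4-[(5-methyl-2-oxo-2H-chromen-4-yl)oxy]but-2-enal; 11 4,4,5,5-tetramethyl-2-(2-methylbut-3-en-2-yl)-1,3,2-dioxaborolane
Product: 13 4-{[(2E,4R)-4-hydroxy-3,7-dimethylocta-2,6-dien-1-yl]oxy}-5-methyl-2H-chromen-2-one, via borate ester 12 (not isolated)
Conditions: (R)-TRIP [(R)-3,3'-bis(2,4,6-triisopropylphenyl)-1,1'-binaphthyl-2,2'-diyl hydrogen phosphate, 10 mol%], 11 (1.5 equiv, added slowly), 4 Å MS, toluene, −30 °C, 48 h; then aq. NaHCO3
Reagents that add atoms: none
Why: Proposed new method: chiral-phosphoric-acid-catalysed enantioselective linear prenylboration of an α-branched γ-aryloxy enal with an achiral tertiary α,α-dimethylallyl pinacolboronate. The P–OH of (R)-TRIP hydrogen-bonds to a boronate oxygen and the P=O to the formyl C–H, which closes a chair six-membered transition state with the alkenyl group of the enal equatorial. The γ-CH2 of the boronate bonds to the Re face of C=O while the C=C shifts to the Me2C=CH position, so the (4R)-borate 12 forms and is hydrolysed on work-up. The gem-dimethyl group makes the reagent achiral (no resolution is needed) and more reactive through strain release, and TRIP is known to accept an axial α-substituent in this transition state. Closest known reaction type: TRIP-catalysed allyl- and crotylboration of aldehydes with pinacol boronates and the TRIP-catalysed kinetic resolution of secondary α-substituted allylboronates.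

Step 6
Reactants: 13 4-{[(2E,4R)-4-hydroxy-3,7-dimethylocta-2,6-dien-1-yl]oxy}-5-methyl-2H-chromen-2-one
Product: 14 (2E,4R)-3,7-dimethyl-1-[(5-methyl-2-oxo-2H-chromen-4-yl)oxy]octa-2,6-dien-4-yl acetate
Conditions: Ac2O (1.5 equiv), pyridine (3 equiv), DMAP (5 mol%), CH2Cl2, 0 °C to rt
Reagents that add atoms: acetic anhydride, CC(=O)OC(C)=O
Why: DMAP-catalysed O-acylation of the secondary allylic alcohol does not touch the C–O stereocentre, so the (R) configuration is kept and the lactone and enol ether survive the mild base.

## Compound list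

1 | 1-(2-hydroxy-6-methylphenyl)ethan-1-one | CC(=O)c1c(C)cccc1O | starting material
2 | diethyl carbonate | CCOC(=O)OCC | starting material
3 | ethyl 3-(2-hydroxy-6-methylphenyl)-3-oxopropanoate | CCOC(=O)CC(=O)c1c(C)cccc1O | intermediate
4 | 4-hydroxy-5-methyl-2H-chromen-2-one | Cc1cccc2oc(=O)cc(O)c12 | intermediate
5 | 3-methylbut-2-en-1-ol | CC(C)=CCO | starting material
6 | 5-methyl-4-[(3-methylbut-2-en-1-yl)oxy]-2H-chromen-2-one | CC(C)=CCOc1cc(=O)oc2cccc(C)c12 | intermediate
7 | (2E)-2-methyl-4-[(5-methyl-2-oxo-2H-chromen-4-yl)oxy]but-2-enal | O=C/C(C)=C/COc1cc(=O)oc2cccc(C)c12 | intermediate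
8 | (3-methylbut-2-en-1-yl)magnesium chloride | CC(C)=CC[Mg]Cl | starting material
9 | 2-isopropoxy-4,4,5,5-tetramethyl-1,3,2-dioxaborolane | CC(C)OB1OC(C)(C)C(C)(C)O1 | starting material
10 | chloromagnesium isopropoxy(2-methylbut-3-en-2-yl)(pinacolato)borate | CC(C)O[B-]1(OC(C)(C)C(C)(C)O1)C(C)(C)C=C.Cl[Mg+] | intermediate
11 | 4,4,5,5-tetramethyl-2-(2-methylbut-3-en-2-yl)-1,3,2-dioxaborolane | C=CC(C)(C)B1OC(C)(C)C(C)(C)O1 | intermediate
12 | 4-{[(2E,4R)-3,7-dimethyl-4-[(4,4,5,5-tetramethyl-1,3,2-dioxaborolan-2-yl)oxy]octa-2,6-dien-1-yl]oxy}-5-methyl-2H-chromen-2-one | CC1(C)OB(O[C@H](CC=C(C)C)/C(C)=C/COc2cc(=O)oc3cccc(C)c23)OC1(C)C | intermediate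
13 | 4-{[(2E,4R)-4-hydroxy-3,7-dimethylocta-2,6-dien-1-yl]oxy}-5-methyl-2H-chromen-2-one | O[C@H](CC=C(C)C)/C(C)=C/COc1cc(=O)oc2cccc(C)c12 | intermediate
14 | (2E,4R)-3,7-dimethyl-1-[(5-methyl-2-oxo-2H-chromen-4-yl)oxy]octa-2,6-dien-4-yl acetate | CC(=O)O[C@H](CC=C(C)C)/C(C)=C/COc1cc(=O)oc2cccc(C)c12 | target

## Step count and risk

Total step count: 6. Longest linear sequence: 5 (steps 1, 2, 3, 5, 6); step 4 makes the boron reagent on a side branch.

The three steps most likely to fail:

Step 5 (the new prenylboration). The risks are a racemic background addition of the reactive tertiary boronate, boron 1,3-shift to the linear prenyl boronate (which would give the branched 1,1-dimethylallyl carbinol), and lower enantioselectivity with the α-branched enal. The fallback uses known chemistry. It sets out from enal 7. TRIP-catalysed allylboration with commercial allylboronic acid pinacol ester [(R)-TRIP 5 mol%, toluene, −30 °C; established for aryl and alkenyl aldehydes] gives, through the borate ester 5-methyl-4-{[(2E,4R)-3-methyl-4-[(4,4,5,5-tetramethyl-1,3,2-dioxaborolan-2-yl)oxy]hepta-2,6-dien-1-yl]oxy}-2H-chromen-2-one F1 (not isolated), the homoallylic alcohol 4-{[(2E,4R)-4-hydroxy-3-methylhepta-2,6-dien-1-yl]oxy}-5-methyl-2H-chromen-2-one F2. Cross-metathesis of F2 with 2-methylbut-2-ene as co-solvent [second-generation Grubbs catalyst RuCl2(=CHPh)(H2IMes)(PCy3), 5 mol%, CH2Cl2, 40 °C] turns the vinyl end into the 2-methylprop-1-enyl end; the trisubstituted side-chain alkene and the coumarin double bond do not take part. The fallback comes back to the route at alcohol 13 and costs one extra step.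

Step 3 (SeO2 oxidation). The risks are a mixture of allylic alcohol and aldehyde, loss of the allylic coumarinyl ether under the acidic selenium conditions, and Claisen rearrangement on heating. The fallback builds the enal by olefin metathesis instead of oxidation. It sets out from 4. O-allylation with allyl bromide (K2CO3, acetone, 56 °C) gives 5-methyl-4-(prop-2-en-1-yloxy)-2H-chromen-2-one F3. Cross-metathesis of F3 with methacrolein [5 equiv; second-generation Hoveyda–Grubbs catalyst RuCl2(=CH-C6H4-2-OiPr)(H2IMes), 5 mol%, CH2Cl2, 40 °C] gives the (E)-enal directly. The fallback comes back to the route at 7 with the same step count.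

Step 2 (Mitsunobu etherification). The risk is competing C3-prenylation and formation of the 2-alkoxychromone isomer. The fallback reverses the polarity so that only the C4–O bond can form. It sets out from 4. Neat POCl3 at 100 °C gives 4-chloro-5-methyl-2H-chromen-2-one F4. Addition–elimination of the sodium alkoxide of 5 (NaH, THF, 0 °C) on F4 gives the prenyl ether. The fallback comes back to the route at 6 and costs one extra step.

## Further compounds

F1 | step 5 | 5-methyl-4-{[(2E,4R)-3-methyl-4-[(4,4,5,5-tetramethyl-1,3,2-dioxaborolan-2-yl)oxy]hepta-2,6-dien-1-yl]oxy}-2H-chromen-2-one | CC1(C)OB(O[C@H](CC=C)/C(C)=C/COc2cc(=O)oc3cccc(C)c23)OC1(C)C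
F2 | step 5 | 4-{[(2E,4R)-4-hydroxy-3-methylhepta-2,6-dien-1-yl]oxy}-5-methyl-2H-chromen-2-one | O[C@H](CC=C)/C(C)=C/COc1cc(=O)oc2cccc(C)c12
F3 | step 3 | 5-methyl-4-(prop-2-en-1-yloxy)-2H-chromen-2-one | C=CCOc1cc(=O)oc2cccc(C)c12
F4 | step 2 | 4-chloro-5-methyl-2H-chromen-2-one | Cc1cccc2oc(=O)cc(Cl)c12
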